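**Plan**

1. Retrosynthesis: the butenolide (C16=O, C15–O) goes back to a 2-silyl-3-furyl group and C12–C13 is cut to a C11–C12 epoxide plus a 3-lithiofuran; C8=C17 goes back to a ketone and C11–O to the β-carbon of a C9=C11 enone.
2. Ring A is then opened at C3–C4 and C4–C7 is closed instead: C4 with both methyls, C5, C6, C7, C8, C9, C10 and the C10 methyl are the ten carbons of (+)-verbenone, with its carbonyl as C8 and its cyclobutane holding C4, C5, C6 and C7.
3. The remaining cuts are C1–C10 (allyl cuprate addition), C2=C3–Si (alkyne from the aldehyde, then hydrosilylation) and C9=C11 (aldol condensation with a silyloxyacetaldehyde).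
4. Forward: ring B is the six-membered ring of the pinane from the start; the C10 arm and C9 alkylidene are attached; ring A closes as the cyclobutane opens; then C11–OH, C8=CH2, the epoxide, the furan and last the butenolide ring.
5. Stereochemistry: C5 comes from verbenone; C10 from cuprate addition anti to the gem-dimethyl bridge (this also fixes the trans fusion); C11 and C9 from borylation and protonation of the C9=C11 enone on the α face, anti to the axial C10 methyl.

Key step: step 7

Numbering: labdane numbering is used for all compounds; in the pinane intermediates C8 is the carbonyl carbon, C9 the CH2 beside it, C10 the quaternary carbon, C5 and C7 the bridgeheads, C4 the CMe2 bridge, C6 the CH2 bridge, and C1–C3 the arm on C10.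

Remark: the vinylsilane is carried as the Z isomer with a triethylsilyl group, because only a silyl group cis to C1 becomes axial in the chair closure and can stabilise the C2 cation; an E vinylsilane would keep silicon equatorial.

Remark: (+)-verbenone, allylmagnesium bromide, (triisopropylsilyloxy)acetaldehyde and 3-bromofuran are taken as commercial.

**Route**

Step 1
Reactants: 1 (1R,5R)-(+)-verbenone; 2 allylmagnesium bromide
Product: 4 (1R,4R,5R)-4-allyl-4,6,6-trimethylbicyclo[3.1.1]heptan-2-one, via trimethylsilyl enol ether 3 (not isolated)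
Conditions: CuBr·SMe2, Me3SiCl, THF, −78 °C; then 1 M HCl, 0 °C
Reagents that add atoms: chlorotrimethylsilane, C[Si](C)(C)Cl (silicon of intermediate 3 only)
Why: Copper-mediated conjugate allylation, accelerated by Me3SiCl which traps the enolate as 3 and suppresses 1,2-addition; the allyl group should enter the β-carbon from the side of the CH2 bridge, anti to the gem-dimethyl bridge, which sets C10 with its methyl syn to the CMe2 bridge.

Step 2
Reactants: 4 (1R,4R,5R)-4-allyl-4,6,6-trimethylbicyclo[3.1.1]heptan-2-one
Product: 6 keto aldehyde (C10–CH2–CHO), via ozonide 5 (not isolated)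
Conditions: O3, CH2Cl2, −78 °C; then Me2S, −78 °C → rt
Reagents that add atoms: ozone, [O-][O+]=O
Why: Ozonolysis with reductive work-up cleaves the only C=C bond and leaves the ketone and the quaternary C10 untouched.

Step 3
Reactants: 6 keto aldehyde
Product: 7 propargyl ketone (C10–CH2–C≡CH)
Conditions: dimethyl (1-diazo-2-oxopropyl)phosphonate, K2CO3, MeOH, 0 °C → rt
Reagents that add atoms: dimethyl (1-diazo-2-oxopropyl)phosphonate, CC(=O)C(=[N+]=[N-])P(=O)(OC)OC
Why: Seyferth–Gilbert homologation in the Ohira–Bestmann variant turns the aldehyde into the terminal alkyne, the hindered ketone reacting far more slowly and no stereocentre being epimerisable.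

Step 4
Reactants: 7 propargyl ketone
Product: 8 (Z)-vinylsilane ketone (C10–CH2–CH=CH–SiEt3)
Conditions: Et3SiH, [RuCl2(p-cymene)]2 (cat.), CH2Cl2, 40 °C
Reagents that add atoms: triethylsilane, CC[SiH](CC)CC
Why: Ruthenium-catalysed trans-hydrosilylation of a terminal alkyne places silicon on the terminal carbon and should give the (Z)-vinylsilane that the ring closure needs.

Step 5
Reactants: 8 (Z)-vinylsilane ketone; 9 (triisopropylsilyloxy)acetaldehyde
Product: 11 aldol adduct (C9–CH(OH)–CH2OSi(i-Pr)3; mixture at C9 and C11), via lithium enolate 10 (not isolated)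
Conditions: LDA, THF, −78 °C; then 9, −78 °C; pH 7 buffer
Reagents that add atoms: lithium diisopropylamide, [Li]N(C(C)C)C(C)C (lithium of intermediate 10 only)
Why: Directed aldol addition of a lithium enolate; only C9 can be deprotonated because C7 is a bridgehead, and the new centres at C9 and C11 need no control since both become sp2 in step 6.

Step 6
Reactants: 11 aldol adduct
Product: 13 bicyclic enone with (Z)-C9=C11H–CH2OSi(i-Pr)3 and the (Z)-silylallyl arm on C10, via mesylate 12 (not isolated)
Conditions: MsCl, Et3N, CH2Cl2, 0 °C; then DBU, rt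
Reagents that add atoms: methanesulfonyl chloride, CS(=O)(=O)Cl (mesyl group of intermediate 12 only)
Why: Mesylation and E1cB elimination complete the aldol condensation, and the CH2OSi group should end up syn to the carbonyl (Z) because the other isomer would press it against the quaternary C10 (allylic 1,3-strain).

Step 7
Reactants: 13 bicyclic enone
Product: 14 trans-fused octalin enone (ring A closed with C2=C3; 5α-H; 10β-CH3; (Z)-C9=C11)
Conditions: BF3·OEt2 (1.5 equiv), CH2Cl2, −78 → 0 °C; aq NaHCO3
Reagents that add atoms: none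
Why: Proposed new method: BF3 bound to the C8 carbonyl weakens the strained C4–C7 bond, the only cyclobutane bond α,β to C8 that can leave as a tertiary cation, and heterolysis gives a boron dienolate and the C4 cation with release of the ring strain. The closest known reaction types are the Lewis-acid opening of pinane ketones such as nopinone and verbanone (BF3·OEt2 with Ac2O and Zn(OAc)2) to tertiary cations and the vinylsilane-terminated cation–olefin cyclisation; joining them in one operation on an α-alkylidene ketone is new. On the freed ring B the cationic C5 substituent and the C10 arm are trans and both equatorial, so the cation reaches the silicon-bearing C3 through a chair in a 6-endo-trig closure that forms C3–C4 and ring A. With the Z vinylsilane the C3–Si bond becomes axial and overlaps with the empty orbital at C2, and fluoride-assisted loss of Et3Si leaves the double bond at C2=C3 only. No stereocentre is created: C5 and C10 are carried over, and the trans fusion is dictated by the anti addition of step 1. The step needs capture of the cation by the vinylsilane to outrun proton loss to an isopropenyl group, fluoride capture and attack of the vinylsilane on the BF3-bound enone, which the intramolecular chair, the β-silicon effect and the poor nucleophilicity of a vinylsilane toward an enone should secure; aqueous work-up protonates the dienolate at C7 and returns the enone.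

Step 8
Reactants: 14 trans-fused octalin enone
Product: 16 β-hydroxy ketone (C11–OH configured as in the target; 9α-H; side chain equatorial), via C11 pinacol boronate 15 (not isolated)
Conditions: B2pin2, CuCl (cat.), Xantphos (cat.), NaOtBu (cat.), MeOH, THF, rt; then NaBO3·4H2O, THF/H2O, rt
Reagents that add atoms: bis(pinacolato)diboron, CC1(C)OB(OC1(C)C)B1OC(C)(C)C(C)(C)O1 (boronate of intermediate 15 only); sodium perborate, [Na+].[Na+].O[B-]1(O)OO[B-](O)(O)OO1 (the C11 oxygen)
Why: Copper-catalysed conjugate borylation followed by stereoretentive C–B oxidation; (Xantphos)Cu–Bpin should add to the α face of C9=C11, anti to the axial C10 methyl, which with the Z alkylidene sets C11 as in the target, and protonation of the enolate on the same face puts H-9 α, the epimer also favoured at equilibrium.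

Step 9
Reactants: 16 β-hydroxy ketone
Product: 17 ring-A-saturated β-hydroxy ketone
Conditions: H2 (1 atm), Pd/C, EtOAc, rt
Reagents that add atoms: none
Why: Heterogeneous catalytic hydrogenation saturates the cis-disubstituted C2=C3 bond, the only alkene left, without touching the ketone or the silyl ether and without creating a stereocentre.

Step 10
Reactants: 17 ring-A-saturated β-hydroxy ketone
Product: 18 C11 triethylsilyl ether
Conditions: Et3SiOTf, 2,6-lutidine, CH2Cl2, −78 °C
Reagents that add atoms: triethylsilyl trifluoromethanesulfonate, CC[Si](CC)(CC)OS(=O)(=O)C(F)(F)F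
Why: Silylation of the hindered secondary alcohol with a silyl triflate and a non-nucleophilic base blocks retro-aldol and β-elimination before the olefination.

Step 11
Reactants: 18 C11 triethylsilyl ether
Product: 19 exocyclic methylene compound (C8=C17H2)
Conditions: Cp2TiMe2, toluene, 70 °C, dark
Reagents that add atoms: dimethyltitanocene, C[Ti](C)(C1C=CC=C1)C1C=CC=C1
Why: Petasis methylenation through Cp2Ti=CH2 is non-basic, so the hindered, enolisable β-silyloxy ketone should be olefinated without epimerisation at C9 or loss of the C11 silyloxy group.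

Step 12
Reactants: 19 exocyclic methylene compound
Product: 20 C11,C12-diol
Conditions: Bu4NF, THF, rt
Reagents that add atoms: none
Why: Fluoride-induced desilylation removes both silyl ethers while the 1,1-disubstituted alkene is inert.

Step 13
Reactants: 20 C11,C12-diol
Product: 22 terminal C11–C12 epoxide, via primary tosylate 21 (not isolated)
Conditions: NaH, 1-(p-toluenesulfonyl)imidazole, THF, 0 °C → rt
Reagents that add atoms: 1-(p-toluenesulfonyl)imidazole, Cc1ccc(cc1)S(=O)(=O)n1ccnc1 (tosyl group of intermediate 21 only)
Why: Selective sulfonylation of the primary hydroxyl and intramolecular Williamson etherification (SN2 at C12) give the epoxide with C11 untouched.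

Step 14
Reactants: 23 3-bromofuran
Product: 25 3-bromo-2-(trimethylsilyl)furan, via 3-bromo-2-lithiofuran 24 (not isolated)
Conditions: LDA, THF, −78 °C; then Me3SiCl, −78 °C → rt
Reagents that add atoms: chlorotrimethylsilane, C[Si](C)(C)Cl; lithium diisopropylamide, [Li]N(C(C)C)C(C)C (lithium of intermediate 24 only)
Why: Directed deprotonation at C2, flanked by the ring oxygen and bromine, followed by C-silylation at low temperature where the bromine does not migrate.

Step 15
Reactants: 22 terminal C11–C12 epoxide; 25 3-bromo-2-(trimethylsilyl)furan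
Product: 27 C11 alcohol with 2-silyl-3-furyl group on C12, via 3-lithio-2-(trimethylsilyl)furan 26 (not isolated)
Conditions: 25, n-BuLi, THF, −78 °C; then BF3·OEt2 and 22, −78 °C
Reagents that add atoms: n-butyllithium, [Li]CCCC (lithium of intermediate 26 only)
Why: Bromine–lithium exchange and BF3-assisted SN2 opening of the terminal epoxide at C12 form C12–C13 and leave C11 with its configuration.

Step 16
Reactants: 27 C11 alcohol
Product: 28 C11 acetate
Conditions: Ac2O, Et3N, DMAP (cat.), CH2Cl2, rt
Reagents that add atoms: acetic anhydride, CC(=O)OC(C)=O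
Why: DMAP-catalysed acylation of the secondary alcohol, done now so that O-11 cannot lactonise onto C16 later.

Step 17
Reactants: 28 C11 acetate
Product: 31 C15-hydroxybutenolide (carbonyl C16 next to C13), via endoperoxide 29 (not isolated), via silyl ester 30 (not isolated)
Conditions: O2, hν (visible), tetraphenylporphyrin (cat.), CH2Cl2, −78 °C; then H2O, rt
Reagents that add atoms: dioxygen, O=O
Why: Singlet-oxygen [4+2] cycloaddition to the 2-silylfuran and silyl migration within the endoperoxide make the silicon-bearing carbon the carboxyl carbon C16, while the 1,1-disubstituted alkene reacts far more slowly in the ene mode.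

Step 18
Reactants: 31 C15-hydroxybutenolide
Product: 32 target (CNP0182424.2)
Conditions: NaBH4, EtOH, 0 °C; then 1 M HCl
Reagents that add atoms: none
Why: Borohydride reduces the aldehyde of the ring-opened 4-oxo-2-enoate form and acidification relactonises to the butenolide, the acetate surviving the short exposure at 0 °C.

**Compound list**

1 | (1R,5R)-(+)-verbenone | O=C1C=C(C)[C@H]2C[C@@H]1C2(C)C | starting material
2 | allylmagnesium bromide | C=CC[Mg]Br | starting material
3 | trimethylsilyl enol ether of 4 (C8–OSiMe3, C8=C9; not isolated) | C[Si](C)(C)OC1=C[C@@](C)(CC=C)[C@H]2C[C@@H]1C2(C)C | intermediate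
4 | (1R,4R,5R)-4-allyl-4,6,6-trimethylbicyclo[3.1.1]heptan-2-one; allyl anti to the CMe2 bridge | O=C1C[C@@](C)(CC=C)[C@H]2C[C@@H]1C2(C)C | intermediate
5 | ozonide (1,2,4-trioxolane) of the allyl group of 4 (not isolated) | O=C1C[C@@](C)(CC3OCOO3)[C@H]2C[C@@H]1C2(C)C | intermediate
6 | keto aldehyde: 4 with C10–CH2–CHO in place of allyl | O=C1C[C@@](C)(CC=O)[C@H]2C[C@@H]1C2(C)C | intermediate
7 | propargyl ketone: C10–CH2–C≡CH | O=C1C[C@@](C)(CC#C)[C@H]2C[C@@H]1C2(C)C | intermediate
8 | (Z)-vinylsilane ketone: C10–CH2–CH=CH–SiEt3 | O=C1C[C@@](C)(C/C=C\[Si](CC)(CC)CC)[C@H]2C[C@@H]1C2(C)C | intermediate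
9 | (triisopropylsilyloxy)acetaldehyde | O=CCO[Si](C(C)C)(C(C)C)C(C)C | starting material
10 | lithium enolate of 8 (C8–OLi, C8=C9; not isolated) | [Li]OC1=C[C@@](C)(C/C=C\[Si](CC)(CC)CC)[C@H]2C[C@@H]1C2(C)C | intermediate
11 | aldol adduct: 8 with C9–CH(OH)–CH2OSi(i-Pr)3, mixture at C9 and C11 | O=C1C(C(O)CO[Si](C(C)C)(C(C)C)C(C)C)[C@@](C)(C/C=C\[Si](CC)(CC)CC)[C@H]2C[C@@H]1C2(C)C | intermediate
12 | C11 mesylate of 11 (not isolated) | O=C1C(C(OS(C)(=O)=O)CO[Si](C(C)C)(C(C)C)C(C)C)[C@@](C)(C/C=C\[Si](CC)(CC)CC)[C@H]2C[C@@H]1C2(C)C | intermediate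
13 | key-step precursor: bicyclo[3.1.1]heptan-2-one with (Z)-C9=C11H–CH2OSi(i-Pr)3 (CH2O syn to C=O), C10 methyl and C10 (Z)-3-(triethylsilyl)allyl arm anti to the CMe2 bridge | O=C1/C(=C\CO[Si](C(C)C)(C(C)C)C(C)C)[C@@](C)(C/C=C\[Si](CC)(CC)CC)[C@H]2C[C@@H]1C2(C)C | intermediate
14 | key-step product: (4aS,8aS)-1-[(Z)-2-(triisopropylsilyloxy)ethylidene]-5,5,8a-trimethyl-3,4,4a,5,8,8a-hexahydronaphthalen-2(1H)-one (trans-fused, C2=C3 in ring A) | O=C1CC[C@H]2C(C)(C)C=CC[C@]2(C)/C1=C/CO[Si](C(C)C)(C(C)C)C(C)C | intermediate
15 | C11 pinacol boronate: 9α-H, boron on C11 from the α face (not isolated) | O=C1CC[C@H]2C(C)(C)C=CC[C@]2(C)[C@H]1[C@@H](CO[Si](C(C)C)(C(C)C)C(C)C)B1OC(C)(C)C(C)(C)O1 | intermediate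
16 | β-hydroxy ketone: C8=O, 9α-H, C11–OH as in the target (reads 11S while C12 carries oxygen), C12–OSi(i-Pr)3, C2=C3 | O=C1CC[C@H]2C(C)(C)C=CC[C@]2(C)[C@H]1[C@@H](CO[Si](C(C)C)(C(C)C)C(C)C)O | intermediate
17 | 16 with ring A saturated | O=C1CC[C@H]2C(C)(C)CCC[C@]2(C)[C@H]1[C@@H](CO[Si](C(C)C)(C(C)C)C(C)C)O | intermediate
18 | C11 triethylsilyl ether of 17 | O=C1CC[C@H]2C(C)(C)CCC[C@]2(C)[C@H]1[C@@H](CO[Si](C(C)C)(C(C)C)C(C)C)O[Si](CC)(CC)CC | intermediate
19 | 8(17)-methylene compound with C11–OSiEt3 and C12–OSi(i-Pr)3 | C=C1CC[C@H]2C(C)(C)CCC[C@]2(C)[C@H]1[C@@H](CO[Si](C(C)C)(C(C)C)C(C)C)O[Si](CC)(CC)CC | intermediate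
20 | C11,C12-diol with 8(17)-methylene | C=C1CC[C@H]2C(C)(C)CCC[C@]2(C)[C@H]1[C@@H](CO)O | intermediate
21 | C12 tosylate of 20 (not isolated) | C=C1CC[C@H]2C(C)(C)CCC[C@]2(C)[C@H]1[C@@H](COS(=O)(=O)c1ccc(C)cc1)O | intermediate
22 | C11–C12 epoxide, C11 as in the target | C=C1CC[C@H]2C(C)(C)CCC[C@]2(C)[C@H]1[C@@H]1OC1 | intermediate
23 | 3-bromofuran | Brc1ccoc1 | starting material
24 | 3-bromo-2-lithiofuran (not isolated) | [Li]c1occc1Br | intermediate
25 | 3-bromo-2-(trimethylsilyl)furan | C[Si](C)(C)c1occc1Br | intermediate
26 | 3-lithio-2-(trimethylsilyl)furan (not isolated) | C[Si](C)(C)c1occc1[Li] | intermediate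
27 | (11R)-alcohol with 2-(trimethylsilyl)furan-3-yl on C12 | C=C1CC[C@H]2C(C)(C)CCC[C@]2(C)[C@H]1[C@@H](Cc1ccoc1[Si](C)(C)C)O | intermediate
28 | (11R)-acetate of 27 | C=C1CC[C@H]2C(C)(C)CCC[C@]2(C)[C@H]1[C@@H](Cc1ccoc1[Si](C)(C)C)OC(C)=O | intermediate
29 | furan endoperoxide of 28 (not isolated) | C=C1CC[C@H]2C(C)(C)CCC[C@]2(C)[C@H]1[C@@H](CC1=CC2OOC1([Si](C)(C)C)O2)OC(C)=O | intermediate
30 | trimethylsilyl (Z)-4-oxobut-2-enoate carrying the side chain on C13 (not isolated) | C=C1CC[C@H]2C(C)(C)CCC[C@]2(C)[C@H]1[C@@H](C/C(=C/C=O)C(=O)O[Si](C)(C)C)OC(C)=O | intermediate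
31 | C15-hydroxybutenolide (C16 carbonyl on C13, mixture at C15) | C=C1CC[C@H]2C(C)(C)CCC[C@]2(C)[C@H]1[C@@H](CC1=CC(O)OC1=O)OC(C)=O | intermediate
32 | (5S,9S,10S,11R)-11-acetoxylabda-8(17),13-dien-16,15-olide (CNP0182424.2) | C=C1CC[C@H]2C(C)(C)CCC[C@]2(C)[C@H]1[C@@H](CC1=CCOC1=O)OC(C)=O | target

**Step count and risks**

Total steps: 18. Longest linear sequence: 17 (steps 1–13 and 15–18); step 14 prepares furan 25 on the side.

Steps most likely to fail:

1. Step 7 (key step). The cyclobutane may resist heterolysis under BF3 alone, or the C4 cation may be quenched by proton loss or fluoride before it reaches C3. Fallback, from 13 back to 14, in separate known operations. The cyclobutane is opened under the established acylative conditions for pinane ketones (Ac2O, Zn(OAc)2, BF3·OEt2, 0 °C → rt), which should give the ring-opened dienyl acetate with a tertiary C4 acetate F1. The C4 acetate is then ionised on its own (SnCl4, CH2Cl2, −78 °C) for a vinylsilane-terminated cation–olefin cyclisation to the dienol acetate of the octalin F2. K2CO3 in MeOH cleaves the enol acetate and gives 14.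

2. Step 1. Addition of the allyl metal to the carbonyl, or allyl–allyl coupling, may compete with conjugate addition at the hindered β-carbon. Fallback, from 1 back to 6. CuI-catalysed conjugate addition of vinylmagnesium bromide, which is established on verbenone with the same facial sense, should give the vinyl ketone F3. Hydroboration–oxidation (BH3·THF, then NaOH/H2O2), which also reduces the ketone, gives the diol F4. Double oxidation with Dess–Martin periodinane returns keto aldehyde 6, so the allyl group and the ozonolysis are bypassed.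

3. Step 8. Addition of the boryl copper species to the hindered trisubstituted enone may be slow, or the C12 silyloxy group may be lost by β-elimination from the C11 boronate. Fallback, from 14 back to 16. Nucleophilic epoxidation (t-BuOOH, DBU, CH2Cl2) from the α face should give the α,β-epoxy ketone F5. SmI2 (THF/MeOH, −78 °C) then cleaves the C9–O bond reductively, and protonation of the enolate gives 16 with the same C11 configuration.

**Further compounds**

F1 | step 7 | ring-opened dienyl acetate: C7=C8–OAc, (Z)-C9=C11, C5–C(CH3)2OAc, (Z)-silylallyl arm on C10 | CC(=O)OC1=CC[C@@H](C(C)(C)OC(C)=O)[C@](C)(C/C=C\[Si](CC)(CC)CC)/C1=C/CO[Si](C(C)C)(C(C)C)C(C)C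
F2 | step 7 | C7=C8 dienol acetate of 14 | CC(=O)OC1=CC[C@H]2C(C)(C)C=CC[C@]2(C)/C1=C/CO[Si](C(C)C)(C(C)C)C(C)C
F3 | step 1 | 4-vinyl-4,6,6-trimethylbicyclo[3.1.1]heptan-2-one, vinyl anti to the CMe2 bridge | O=C1C[C@@](C)(C=C)[C@H]2C[C@@H]1C2(C)C
F4 | step 1 | diol: C8 carbinol and C10–CH2CH2OH | OC1C[C@@](C)(CCO)[C@H]2C[C@@H]1C2(C)C
F5 | step 8 | C9,C11 α-epoxy ketone of 14 | O=C1CC[C@H]2C(C)(C)C=CC[C@]2(C)[C@]13O[C@@H]3CO[Si](C(C)C)(C(C)C)C(C)C
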